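**Retrosynthetic overview**
1. The C3=C4 alkene of target 16 comes last, by dehydration of chroman-4-ol 15, so the light- and heat-sensitive 2H-chromene is never stressed.
2. The C2 methyl of 14 comes from a C2-CH2CHO arm (13) by rhodium decarbonylation. Aldehyde 13 comes from bicyclic lactol 9 (oxidise, open, silylate, reduce).
3. Key disconnection: the C3-C4 bond of 9, formed by an amine-catalysed vinylogous aldol between salicylaldehyde 4 and phytenal 6.
4. Aldehyde 4 comes from 2,5-dimethylhydroquinone. Enal 6 comes from natural phytol, which supplies 4'R and 8'R.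
5. Ring order: the arene is bought, the pyran ring (O1-C2, sets C2) closes in step 4, and a temporary lactol ring forms in step 4 and is opened in step 6.

**Assumption:** the SMILES reads as (2S,4'R,8'R), that is C2 opposite to natural tocopherols, and natural-source phytol is (7R,11R); its E/Z ratio is irrelevant because step 4 erases it.

**Step 1**
Reactants: 1 2,5-dimethylbenzene-1,4-diol
Product: 2 4-[(tert-butyldimethylsilyl)oxy]-2,5-dimethylphenol
Conditions: TBSCl (1.0 equiv), imidazole (2.2 equiv), DMF, 0 °C → rt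
Reagents that add atoms: tert-butyldimethylsilyl chloride (TBSCl), CC(C)(C)[Si](C)(C)Cl
Why: Silyl ether formation on a symmetric hydroquinone can give only one mono-ether, and unreacted 1 and the bis-ether are separated by chromatography and recycled.

**Step 2**
Reactants: 2 4-[(tert-butyldimethylsilyl)oxy]-2,5-dimethylphenol
Product: 4 5-[(tert-butyldimethylsilyl)oxy]-2-hydroxy-3,6-dimethylbenzaldehyde, via salicyl alcohol 3 (not isolated)
Conditions: MgCl2 (2 equiv), Et3N (4 equiv), (CH2O)n (6 equiv), THF, reflux; cold 1 M HCl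
Reagents that add atoms: paraformaldehyde (reacts as formaldehyde), C=O
Why: In this Casnati–Skattebøl ortho-formylation the magnesium phenoxide delivers formaldehyde to the only free ortho carbon, and a second formaldehyde oxidises the benzylic alkoxide by hydride transfer.

**Step 3**
Reactants: 5 (2E,7R,11R)-phytol
Product: 6 (2E,7R,11R)-3,7,11,15-tetramethylhexadec-2-enal (phytenal)
Conditions: activated MnO2 (15 equiv), CH2Cl2, rt
Reagents that add atoms: none
Why: MnO2 oxidises the allylic alcohol selectively and leaves the two remote methyl stereocentres untouched.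

**Step 4 (key step)**
Reactants: 4 5-[(tert-butyldimethylsilyl)oxy]-2-hydroxy-3,6-dimethylbenzaldehyde; 6 phytenal (1.5 equiv)
Product: 9 tricyclic (2S,4S)-lactol (chroman numbering), via vinylogous aldol adduct 7 (not isolated), via open hydroxy aldehyde 8 (not isolated)
Conditions: (S)-2-{bis[3,5-bis(trifluoromethyl)phenyl](trimethylsilyloxy)methyl}pyrrolidine (30 mol %), PhCO2H (30 mol %), toluene, rt, 72 h
Reagents that add atoms: none
Why: This is a domino vinylogous aldol/oxa-Michael/lactolisation in which the dienamine of 6 attacks the aldehyde of 4 through its γ-CH2 terminus and the phenol then adds to the iminium ion of the bulky (S)-catalyst, setting C2 as S, while only the isomer with the 4-OH cis to the C2 acetaldehyde arm is trapped as the bicyclic lactol, which fixes C4 as S (the anomeric carbon is uncontrolled and is removed in step 5).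

**Step 5**
Reactants: 9 tricyclic lactol
Product: 10 tricyclic (2S,4S)-δ-lactone
Conditions: TPAP (5 mol %), NMO (1.5 equiv), 4 Å MS, CH2Cl2, rt
Reagents that add atoms: none
Why: The Ley–Griffith oxidation converts lactol to lactone under neutral conditions, and the ester level is much less prone than the aldehyde to retro-oxa-Michael loss of the C2 configuration.

**Step 6**
Reactants: 10 tricyclic lactone
Product: 11 2-[(2S,4S)-6-(TBSO)-4-hydroxy-5,8-dimethyl-2-((4R,8R)-4,8,12-trimethyltridecyl)chroman-2-yl]-N-methoxy-N-methylacetamide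
Conditions: MeNH(OMe)·HCl (3 equiv), AlMe3 (3 equiv), CH2Cl2, 0 °C → rt; aq. Rochelle salt; used crude
Reagents that add atoms: N,O-dimethylhydroxylamine hydrochloride, CNOC.Cl
Why: Weinreb aminolysis with the non-basic aluminium amide cleaves only the acyl C-O bond, so C2 and C4 keep their configuration and the 4-OH is released for protection.

**Step 7**
Reactants: 11 hydroxy Weinreb amide
Product: 12 the 4-O-TBS ether of 11
Conditions: TBSOTf (1.5 equiv), 2,6-lutidine (3 equiv), CH2Cl2, −78 → 0 °C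
Reagents that add atoms: tert-butyldimethylsilyl triflate (TBSOTf), CC(C)(C)[Si](C)(C)OS(=O)(=O)C(F)(F)F
Why: Silylation with the reactive triflate caps the hindered benzylic alcohol, which blocks relactonisation and prevents re-closure to the lactol after step 8.

**Step 8**
Reactants: 12 silylated Weinreb amide
Product: 13 2-[(2S,4S)-4,6-bis(TBSO)-5,8-dimethyl-2-((4R,8R)-4,8,12-trimethyltridecyl)chroman-2-yl]acetaldehyde
Conditions: DIBAL-H (1.3 equiv), THF, −78 °C; aq. Rochelle salt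
Reagents that add atoms: none
Why: Weinreb amide reduction stops at the chelated tetrahedral intermediate and releases the aldehyde only on work-up, and both silyl ethers are inert to DIBAL-H.

**Step 9**
Reactants: 13 chroman-2-acetaldehyde
Product: 14 (2S,4S)-4,6-bis(TBSO)-2,5,8-trimethyl-2-[(4R,8R)-4,8,12-trimethyltridecyl]chroman
Conditions: RhCl(PPh3)3 (1.1 equiv), degassed toluene, 110 °C
Reagents that add atoms: none
Why: In the Tsuji–Wilkinson decarbonylation the alkyl-rhodium hydride has no β-hydrogen because C2 is quaternary, so it can only collapse to CH3, and no bond at C2 is broken.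

**Step 10**
Reactants: 14 bis-silyl chroman
Product: 15 (2S,4S)-2,5,8-trimethyl-2-[(4R,8R)-4,8,12-trimethyltridecyl]chroman-4,6-diol
Conditions: TBAF (4 equiv), THF, 0 °C → rt, Ar; pH 7 buffer
Reagents that add atoms: none
Why: Fluoride desilylation removes both silyl groups, and no carbonyl remains in 14, so basic fluoride cannot trigger a retro-oxa-Michael reaction.

**Step 11**
Reactants: 15 chroman-4,6-diol
Product: 16 (2S)-2,5,8-trimethyl-2-[(4R,8R)-4,8,12-trimethyltridecyl]-2H-chromen-6-ol (target)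
Conditions: p-TsOH·H2O (5 mol %), toluene, 50 °C, 1 h, Ar, amber glassware
Reagents that add atoms: none
Why: Acid-catalysed E1 dehydration proceeds through the O1-stabilised benzylic cation, erases C4 and leaves C2 untouched, while low temperature and darkness suppress electrocyclic ring opening, the racemisation path of 2H-chromenes.

**Compound list**
1 | 2,5-dimethylbenzene-1,4-diol | Cc1cc(O)c(C)cc1O | starting material
2 | 4-[(tert-butyldimethylsilyl)oxy]-2,5-dimethylphenol | Cc1cc(O[Si](C)(C)C(C)(C)C)c(C)cc1O | intermediate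
3 | 4-[(tert-butyldimethylsilyl)oxy]-2-(hydroxymethyl)-3,6-dimethylphenol (formed as its Mg salt) | OCc1c(O)c(C)cc(O[Si](C)(C)C(C)(C)C)c1C | intermediate (not isolated)
4 | 5-[(tert-butyldimethylsilyl)oxy]-2-hydroxy-3,6-dimethylbenzaldehyde | O=Cc1c(O)c(C)cc(O[Si](C)(C)C(C)(C)C)c1C | intermediate
5 | (2E,7R,11R)-3,7,11,15-tetramethylhexadec-2-en-1-ol (natural phytol) | OC/C=C(\C)CCC[C@H](C)CCC[C@H](C)CCCC(C)C | starting material
6 | (2E,7R,11R)-3,7,11,15-tetramethylhexadec-2-enal | O=C/C=C(\C)CCC[C@H](C)CCC[C@H](C)CCCC(C)C | intermediate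
7 | (2E,5S)-5-[5-(TBSO)-2-hydroxy-3,6-dimethylphenyl]-5-hydroxy-3-[(4R,8R)-4,8,12-trimethyltridecyl]pent-2-enal (present as its iminium ion, drawn as the free aldehyde) | O=C/C=C(/C[C@H](O)c1c(O)c(C)cc(O[Si](C)(C)C(C)(C)C)c1C)CCC[C@H](C)CCC[C@H](C)CCCC(C)C | intermediate (not isolated)
8 | 2-[(2S,4S)-6-(TBSO)-4-hydroxy-5,8-dimethyl-2-((4R,8R)-4,8,12-trimethyltridecyl)chroman-2-yl]acetaldehyde | Cc1cc(O[Si](C)(C)C(C)(C)C)c(C)c2c1O[C@@](CC=O)(CCC[C@H](C)CCC[C@H](C)CCCC(C)C)C[C@@H]2O | intermediate (not isolated)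
9 | (2S,4S)-lactol: chroman 8 closed by a C2-CH2-CH(OH)-O-C4 bridge (2,6-methano-1,5-benzodioxocin-4-ol skeleton, anomer mixture) | Cc1cc(O[Si](C)(C)C(C)(C)C)c(C)c2c1O[C@@]3(CCC[C@H](C)CCC[C@H](C)CCCC(C)C)C[C@@H]2OC(O)C3 | intermediate
10 | (2S,4S)-lactone (2,6-methano-1,5-benzodioxocin-4-one skeleton) | Cc1cc(O[Si](C)(C)C(C)(C)C)c(C)c2c1O[C@@]3(CCC[C@H](C)CCC[C@H](C)CCCC(C)C)C[C@@H]2OC(=O)C3 | intermediate
11 | 2-[(2S,4S)-6-(TBSO)-4-hydroxy-5,8-dimethyl-2-((4R,8R)-4,8,12-trimethyltridecyl)chroman-2-yl]-N-methoxy-N-methylacetamide | Cc1cc(O[Si](C)(C)C(C)(C)C)c(C)c2c1O[C@@](CC(=O)N(C)OC)(CCC[C@H](C)CCC[C@H](C)CCCC(C)C)C[C@@H]2O | intermediate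
12 | 2-[(2S,4S)-4,6-bis(TBSO)-5,8-dimethyl-2-((4R,8R)-4,8,12-trimethyltridecyl)chroman-2-yl]-N-methoxy-N-methylacetamide | Cc1cc(O[Si](C)(C)C(C)(C)C)c(C)c2c1O[C@@](CC(=O)N(C)OC)(CCC[C@H](C)CCC[C@H](C)CCCC(C)C)C[C@@H]2O[Si](C)(C)C(C)(C)C | intermediate
13 | 2-[(2S,4S)-4,6-bis(TBSO)-5,8-dimethyl-2-((4R,8R)-4,8,12-trimethyltridecyl)chroman-2-yl]acetaldehyde | Cc1cc(O[Si](C)(C)C(C)(C)C)c(C)c2c1O[C@@](CC=O)(CCC[C@H](C)CCC[C@H](C)CCCC(C)C)C[C@@H]2O[Si](C)(C)C(C)(C)C | intermediate
14 | (2S,4S)-4,6-bis(TBSO)-2,5,8-trimethyl-2-[(4R,8R)-4,8,12-trimethyltridecyl]chroman | Cc1cc(O[Si](C)(C)C(C)(C)C)c(C)c2c1O[C@@](C)(CCC[C@H](C)CCC[C@H](C)CCCC(C)C)C[C@@H]2O[Si](C)(C)C(C)(C)C | intermediate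
15 | (2S,4S)-2,5,8-trimethyl-2-[(4R,8R)-4,8,12-trimethyltridecyl]chroman-4,6-diol | Cc1cc(O)c(C)c2c1O[C@@](C)(CCC[C@H](C)CCC[C@H](C)CCCC(C)C)C[C@@H]2O | intermediate
16 | (2S)-2,5,8-trimethyl-2-[(4R,8R)-4,8,12-trimethyltridecyl]-2H-chromen-6-ol | Cc1cc(O)c(C)c2c1O[C@@](C)(CCC[C@H](C)CCC[C@H](C)CCCC(C)C)C=C2 | target

**Totals:** 11 steps in all. The longest linear sequence is 10 steps (1, 2, 4–11).

**Three steps most likely to fail**

*Step 4.*
- Risk: the aldehyde is hindered, a second γ-position competes, and the yield is moderate. The sense of induction rests on analogy with the known domino reaction of phytenal, and the (R)-catalyst is equally available if the opposite C2 epimer is obtained.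
- Fallback: it sets out from 1 and 5 and comes back at 16.
- C-acetylate 1 with AcOH/BF3·OEt2 at 100 °C to give 1-(2,5-dihydroxy-3,6-dimethylphenyl)ethan-1-one F1.
- Ozonise 5 (O3, CH2Cl2/MeOH, −78 °C, then Me2S) to give (6R,10R)-6,10,14-trimethylpentadecan-2-one F2.
- Condense F1 and F2 with pyrrolidine in toluene (Kabbe aldol condensation/oxa-Michael) to give the 6-hydroxychroman-4-one as a 1:1 mixture of C2 epimers F3.
- Resolve F3 by preparative chromatography on an amylose carbamate chiral phase to give the (2S)-chromanone F4. The 2R epimer is re-equilibrated with pyrrolidine and recycled.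
- Reduce F4 with NaBH4 to give the (2S,4RS)-chroman-4,6-diol F5. Both C4 epimers give 16 under the conditions of step 11.

*Step 9.*
- Risk: the neopentyl-type aldehyde may react slowly, and at 110 °C β-aryloxide loss from the alkyl-rhodium or from the aldehyde could compete.
- Fallback: it sets out from 13 and comes back at 14.
- Pinnick oxidation (NaClO2, NaH2PO4, 2-methyl-2-butene, t-BuOH/H2O) gives the chroman-2-acetic acid F6.
- Coupling with 1-hydroxypyridine-2(1H)-thione (DCC, CH2Cl2, dark) gives the Barton ester F7.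
- Visible-light photolysis of F7 at rt with excess t-BuSH effects radical reductive decarboxylation to 14. The ring is still saturated at this stage, so no 1,2-vinyl shift is possible.

*Step 6.*
- Risk: the Lewis-acidic aluminium reagent could ionise the benzylic lactone C-O bond, or 11 could relactonise before it is silylated.
- Fallback: it sets out from 9 and comes back at 13, bypassing 10–12.
- NaBH4 (THF/MeOH, 0 °C) reduces 9 to the 2-(2-hydroxyethyl)chroman-4-ol F8.
- PivCl/pyridine at 0 °C acylates only the primary alcohol to give the monopivalate F9.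
- TBSOTf/2,6-lutidine gives the 4-O-TBS pivalate F10.
- DIBAL-H at −78 °C removes the pivalate to give the primary alcohol F11.
- Dess–Martin periodinane buffered with NaHCO3 oxidises F11 to 13.

**Further compounds**
F1 | step 4 | 1-(2,5-dihydroxy-3,6-dimethylphenyl)ethan-1-one | CC(=O)c1c(O)c(C)cc(O)c1C
F2 | step 4 | (6R,10R)-6,10,14-trimethylpentadecan-2-one | CC(=O)CCC[C@H](C)CCC[C@H](C)CCCC(C)C
F3 | step 4 | (2RS)-6-hydroxy-2,5,8-trimethyl-2-[(4R,8R)-4,8,12-trimethyltridecyl]chroman-4-one | Cc1cc(O)c(C)c2c1OC(C)(CCC[C@H](C)CCC[C@H](C)CCCC(C)C)CC2=O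
F4 | step 4 | (2S)-6-hydroxy-2,5,8-trimethyl-2-[(4R,8R)-4,8,12-trimethyltridecyl]chroman-4-one | Cc1cc(O)c(C)c2c1O[C@@](C)(CCC[C@H](C)CCC[C@H](C)CCCC(C)C)CC2=O
F5 | step 4 | (2S,4RS)-2,5,8-trimethyl-2-[(4R,8R)-4,8,12-trimethyltridecyl]chroman-4,6-diol | Cc1cc(O)c(C)c2c1O[C@@](C)(CCC[C@H](C)CCC[C@H](C)CCCC(C)C)CC2O
F6 | step 9 | 2-[(2S,4S)-4,6-bis(TBSO)-5,8-dimethyl-2-((4R,8R)-4,8,12-trimethyltridecyl)chroman-2-yl]acetic acid | Cc1cc(O[Si](C)(C)C(C)(C)C)c(C)c2c1O[C@@](CC(=O)O)(CCC[C@H](C)CCC[C@H](C)CCCC(C)C)C[C@@H]2O[Si](C)(C)C(C)(C)C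
F7 | step 9 | 2-thioxopyridin-1(2H)-yl ester of F6 (Barton ester) | Cc1cc(O[Si](C)(C)C(C)(C)C)c(C)c2c1O[C@@](CC(=O)On3ccccc3=S)(CCC[C@H](C)CCC[C@H](C)CCCC(C)C)C[C@@H]2O[Si](C)(C)C(C)(C)C
F8 | step 6 | (2R,4S)-6-(TBSO)-2-(2-hydroxyethyl)-5,8-dimethyl-2-[(4R,8R)-4,8,12-trimethyltridecyl]chroman-4-ol (same spatial arrangement at C2, descriptor changes by CIP priority) | Cc1cc(O[Si](C)(C)C(C)(C)C)c(C)c2c1O[C@@](CCO)(CCC[C@H](C)CCC[C@H](C)CCCC(C)C)C[C@@H]2O
F9 | step 6 | 2-[(2R,4S)-6-(TBSO)-4-hydroxy-5,8-dimethyl-2-((4R,8R)-4,8,12-trimethyltridecyl)chroman-2-yl]ethyl pivalate | Cc1cc(O[Si](C)(C)C(C)(C)C)c(C)c2c1O[C@@](CCOC(=O)C(C)(C)C)(CCC[C@H](C)CCC[C@H](C)CCCC(C)C)C[C@@H]2O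
F10 | step 6 | 2-[(2R,4S)-4,6-bis(TBSO)-5,8-dimethyl-2-((4R,8R)-4,8,12-trimethyltridecyl)chroman-2-yl]ethyl pivalate | Cc1cc(O[Si](C)(C)C(C)(C)C)c(C)c2c1O[C@@](CCOC(=O)C(C)(C)C)(CCC[C@H](C)CCC[C@H](C)CCCC(C)C)C[C@@H]2O[Si](C)(C)C(C)(C)C
F11 | step 6 | 2-[(2R,4S)-4,6-bis(TBSO)-5,8-dimethyl-2-((4R,8R)-4,8,12-trimethyltridecyl)chroman-2-yl]ethan-1-ol | Cc1cc(O[Si](C)(C)C(C)(C)C)c(C)c2c1O[C@@](CCO)(CCC[C@H](C)CCC[C@H](C)CCCC(C)C)C[C@@H]2O[Si](C)(C)C(C)(C)C
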